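The numbers are made up; the result is computed.

The sum of free catalyst, catalyst intermediate A and catalyst intermediate B stays at its charge, 0.100 mM, since the steps of the cycle only pass catalyst from one form to another.

    partner + free catalyst → catalyst intermediate A (k1 = 0.099 M⁻¹ s⁻¹)
    starting material + catalyst intermediate A → catalyst intermediate B (k2 = 0.16 M⁻¹ s⁻¹)
    catalyst intermediate B ⇌ free catalyst + target (K3 = 0.040 M, k3 = 0.010 s⁻¹)
    partner → decomposed reagent (k4 = 4.5 × 10⁻⁶ s⁻¹)
    target → over-reaction product (k5 = 7.1 × 10⁻⁶ s⁻¹)
    starting material + target ⇌ idle adduct, settled at all times (K6 = 8.4 M⁻¹)

starting material 0.10 M; partner 1.50 equiv; free catalyst 0.1 mol%; time 2.5 d

- a species is counted by the starting material in it: one idle adduct counts as two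
- amounts and yields of target count idle adduct too
- in an amount of target, one idle adduct counts as one target
- the reaction counts as stopped when no species that holds the starting material changes by six tenths of a point or more over the second half of the time
- what has gone from starting material into another species counts as reacted, even if it can come back
- run time (flask): 2.5 d

* which holds at 2.5 d: what has brought the reaction to rest, or that it has not come to rest (no working catalyst is left / forward and back rates have come level / the partner has run out first / all of the starting material has reacted / it is still moving)
* share of the starting material used up at 2.5 d
* target at 2.5 d, in percent of the starting material charged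
* over-reaction product at 2.5 d, in percent of the starting material charged

A bench rule says that the slowest step of a cycle, the rate-limiting step, sets the rate. At the charge that step is the release of target from catalyst intermediate B, with a wait of 100 s, and the rule gives 1.00 × 10⁻⁶ M s⁻¹, with the starting material used up in 1.16 d. The rule needs the next wait to be far shorter, but free catalyst waits 67.3 s for partner, a ratio of 0.673 to the release, and catalyst intermediate A waits 62.5 s for starting material.

So the waits add. Their sum is the cycle time τ, 230 s at the charge, and the rate is the catalyst total over τ, first order in that total: 4.35 × 10⁻⁷ M s⁻¹. Once target stands in the flask, τ gains a return term, c(free target) over the equilibrium constant of release times the partner wait, and this term belongs to catalyst intermediate B. Each form holds the share of catalyst that its wait has of τ. Partner decays with a half-life of 1.78 d, shorter than the run, so τ grows. My own reckoning therefore sets a ceiling of 94.0% of the starting material charged on turnover through the cycle and expects less; this is no ceiling on conversion, which also counts starting material held in idle adduct, outside the cycle.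

The forecast says it is still moving, with conversion 60%, target 28.4% and over-reaction product 24.3%, on the ground that “Partner remains, and species are still changing”. The simulation gives it is still moving, with conversion 60.2%, target 28.9% and over-reaction product 24.0%, so the forecast stands; a loading of 0.077 mol% or 0.13 mol% moves over-reaction product by 5 points.

At 2.50 d the flask's concentrations, with adduct-bound target taken away, give a partner wait of 385 s and τ of 852 s, 3.70 times its value at the charge, and free catalyst's reckoned share of 45.2% stands beside 45.2% in the flask. In the neighbour flask with 0.600 equiv of partner, at 2.50 d, the partner wait is 1650 s of a τ of 2290 s, a share of 72.1%, and that flask holds 71.9% of its catalyst as free catalyst.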